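| flask | starting material | capture agent | free enzyme | added ligand | temperature | remark | time |
|---|---|---|---|---|---|---|---|
| north | 10 mM | 0.20 mM | 2 µM | 4.1 µM | 40 °C | the very flask that is asked about, followed so far |  |
| north-east | 10 mM | 0.30 mM | 2 µM | 4.1 µM | 35 °C | run made earlier |  |
| flask | 10 mM | 0.200 mM | 2.0 µM | 4.1 µM | 40 °C |  | 2.5 d |

| run | time / h | product / % | starting material / % |
|---|---|---|---|
| north | 4.00 | 13.8 | 85.9 |
| north | 8.00 | 13.7 | 86.0 |
| north | 15.0 | 13.4 | 86.6 |
| north | 25.0 | 14.0 | 86.5 |
| north | 50.0 | 14.0 | 86.3 |
| north-east | 2.50 | 8.1 | 91.7 |
| north-east | 8.00 | 7.9 | 92.0 |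
| north-east | 15.0 | 7.9 | 91.8 |
| north-east | 20.0 | 7.5 | 92.1 |
| north-east | 30.0 | 7.7 | 91.9 |

(each reading ± 0.3 percentage points)

- winter: change nothing and wait 5.0 d more
- noon: at 2.5 d add free enzyme, 50.0% of the amount charged, then wait 5.0 d
- dusk: at 2.5 d take out 90% of the product then present, then wait 5.0 d
- summer: at 2.5 d raise the temperature by 10 K, then wait 5.0 d

- product that was removed still counts
- additions bring no volume worth counting

- product, in percent of the starting material first charged, at 2.5 d
- the option that brings most further product ("none" if no option brings more than 2 percentage points) (winter / noon / dusk / summer / none)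
- product present, with what was taken out counted in, in percent of the starting material first charged, after noon
- product present, with what was taken out counted in, in percent of the starting material first charged, after summer

Add the columns first: at 4.00 h the north flask holds 13.8% product and 85.9% starting material, together 99.7%, so little is going anywhere else. The product then stays flat, 14.0% at 50.0 h, with 86.3% starting material still there, so the north flask has stopped with starting material to spare. The north-east flask is flat as well, near 7.7%.

But what stopped them? Equilibrium is one reading, but then the lower north-east product has to come from its cooler bath. The other reading starts from the smallest charge, free enzyme at 2.0 µM: suppose capture agent removes it for good, making it the limiting reagent.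

The north readings average 13.8%, so 689 is the turnovers per enzyme, the product made over the enzyme charged. The north-east flask reads 391 with more capture agent. The north figure over the north-east figure is 1.76, and the capture agent charges stand at 1.50 the other way round, but the temperatures differ too, so this remains an inference.

If it holds, winter, dusk and summer bring no further product. At noon, 1.00 µM of fresh enzyme meets capture agent of which the first charge can have taken hardly any. So this reckoning gives 6.9 percentage points more, 20.7% in total.

The forecast gives 14% (13.6% to 14.2%) now, noon as best, 20.3% (17% to 21.5%) after noon and 14% (13.6% to 16%) after summer: “Fresh enzyme is trapped the same way, but first makes about half as much again”. This reckoning's noon total is above the forecast's by 0.37 points.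

The steps behind the flask:

    free enzyme → unfolded enzyme (k = 1.80 × 10⁻⁶ s⁻¹, Ea = 276 kJ mol⁻¹)
    starting material + free enzyme ⇌ starting complex (K = 270 M⁻¹, k = 14000 M⁻¹ s⁻¹, Ea = 13.0 kJ mol⁻¹, ΔH = −19.0 kJ mol⁻¹)
    starting complex → free enzyme + product (k = 2.10 s⁻¹, Ea = 79.0 kJ mol⁻¹)
    free enzyme + added ligand ⇌ idle complex (K = 5.40 × 10⁵ M⁻¹, k = 40.0 M⁻¹ s⁻¹, Ea = 51.0 kJ mol⁻¹, ΔH = −27.0 kJ mol⁻¹)
    capture agent + starting complex → trapped intermediate (k = 15.0 M⁻¹ s⁻¹, Ea = 54.0 kJ mol⁻¹)
    (constants at 40 °C)

The flask gives 14.1% at 2.5 d, 21.2% after noon and 14.1% after summer, so noon is best. At 6.00 h the trapped intermediate in the flask already holds 99.5% of the catalyst charged, while 99.0% of the capture agent remains. The turnovers per enzyme read from the north run, 689, put 6.9 points on the added enzyme, against 7.1 points in the flask. For the neighbour charged with 0.0080 mM free enzyme the same number reckons 55.1%, and that neighbour stands at 57.1% with 43% of its starting material left.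

(Readings and results were generated by integration on assumed constants.)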